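A direct plan would grow ring A last on a finished ring B–ring C unit. The 3-hydroxy-4-pyranone A1 would be made by Achmatowicz ring expansion and acid aromatisation, benzylated and iodinated to A2, magnesiated and added to dimethyl squarate A3 to give cyclobutenone A4, and heated to expand A4 into the 5,8-dihydroxyflavone A5. Methylation at O8 and hydrogenolysis would finish. Its weakest steps would be:
- the acid aromatisation to A1, because a vinyl bromide must be hydrolysed beside an ionisable benzylic carbon;
- the thermal ring expansion of A4, because the 6π closure must break the pyranone conjugation while the vinylketene can be trapped by its own hydroxyl;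
- the mono-methylation of A5, an air-sensitive hydroquinone with only chelation to tell O5 from O8.

The new route disconnects ring C from ring A at both junctions at once. With O5 carried as a methyl ether, C5–C8 of ring A bear four equal methoxyls, so C4a and C8a are the two carbons of a mirror-symmetric aryne, 3,4,5,6-tetramethoxybenzyne. Its insertion into the C–O bond of an arylpropiolic acid, followed in the same flask by oxa-Michael closure, would form C8a–O1, C4a–C4 and O1–C2 and deliver the complete flavone with no regiochemical question. O3 would then be added by epoxidation and O5 freed by carbonyl-chelated demethylation. No pyranone is made from a furan, no ring A is grown from a cyclobutenone, and no hydroquinone is mono-alkylated.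

Key step: step 5

Assumption: 1,2,3,4-tetramethoxybenzene and 1-(benzyloxy)-4-ethynylbenzene are taken as catalogue compounds.

Step 1
Reactants: 1 1,2,3,4-tetramethoxybenzene
Product: 4 2,3,4,5-tetramethoxyphenol, via aryllithium 2 (not isolated), via aryl dimethyl boronate 3 (not isolated)
Conditions: n-BuLi (1.1 equiv), TMEDA, THF, 0 °C; B(OMe)3, −78 °C → rt; 30% H2O2, AcOH, 0 °C → rt
Reagents that add atoms: hydrogen peroxide, OO
Why: Directed ortho-metalation beside a methoxyl at one of the two equivalent ring hydrogens, borylation and oxidative boron-to-oxygen aryl shift (ipso-hydroxylation) should give the phenol, the acidic peroxide work-up sparing the oxidation-prone product.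

Step 2
Reactants: 4 2,3,4,5-tetramethoxyphenol
Product: 5 2-bromo-3,4,5,6-tetramethoxyphenol
Conditions: NBS (1.0 equiv), CH2Cl2, −40 → 0 °C, dark
Reagents that add atoms: N-bromosuccinimide, O=C1CCC(=O)N1Br
Why: Electrophilic aromatic bromination at the only free ring position, ortho to the hydroxyl, with dry NBS at low temperature to keep oxidation of the para-methoxyphenol to a quinone in check.

Step 3
Reactants: 5 2-bromo-3,4,5,6-tetramethoxyphenol
Product: 8 2,3,4,5-tetramethoxy-6-(trimethylsilyl)phenyl trifluoromethanesulfonate, via aryl trimethylsilyl ether 6 (not isolated), via lithium 2-silylphenoxide 7 (not isolated)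
Conditions: HMDS, THF, 65 °C, then evaporate; n-BuLi, THF, −100 °C; Tf2O, −100 °C → rt
Reagents that add atoms: hexamethyldisilazane, C[Si](C)(C)N[Si](C)(C)C; trifluoromethanesulfonic anhydride, O=S(=O)(OS(=O)(=O)C(F)(F)F)C(F)(F)F
Why: O-Silylation, bromine–lithium exchange, anionic 1,3-silyl shift from oxygen to carbon (retro-Brook rearrangement) and O-triflation of the phenoxide, the standard passage from an ortho-bromophenol to an ortho-silylaryl triflate aryne precursor.

Step 4
Reactants: 9 1-(benzyloxy)-4-ethynylbenzene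
Product: 11 3-[4-(benzyloxy)phenyl]prop-2-ynoic acid, via lithium acetylide 10 (not isolated)
Conditions: n-BuLi, THF, −78 °C; CO2 (gas), −78 °C → rt; 1 M HCl
Reagents that add atoms: carbon dioxide, O=C=O
Why: Deprotonation of the terminal alkyne and carboxylation of the lithium acetylide, far faster at −78 °C than any benzylic metalation of the ether.

Step 5
Reactants: 8 2,3,4,5-tetramethoxy-6-(trimethylsilyl)phenyl trifluoromethanesulfonate; 11 3-[4-(benzyloxy)phenyl]prop-2-ynoic acid
Product: 14 2-[4-(benzyloxy)phenyl]-5,6,7,8-tetramethoxy-4H-chromen-4-one (4'-benzyloxy-5,6,7,8-tetramethoxyflavone), via tetramethoxybenzyne 12 (not isolated), via 2-acylphenoxide 13 (not isolated)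
Conditions: 8 (1.5 equiv), 11 (1.0 equiv), CsF (4 equiv), THF, 125 °C (sealed tube)
Reagents that add atoms: none
Why: Fluoride should unmask 3,4,5,6-tetramethoxybenzyne 12, the carboxylate of 11 adds to it, the aryl anion so formed attacks its own ester carbonyl through a four-membered transition structure and the benzoxetene alkoxide collapses to the 2-acylphenoxide 13 (net insertion of the aryne into the C–O bond of the acid, forming C8a–O1 and C4a–C4), and 13 then adds to the ynone to form O1–C2. The closest known reaction type is the aryne C–O insertion of carboxylic acids, in its variant with 3-arylpropiolic acids that ends in flavones. Ring C closes by 6-endo-dig oxa-Michael addition, favoured in an aprotic medium because it leads to the conjugated allenolate whereas the 5-exo-dig path to the aurone gives an unstabilised vinyl anion. No stereocentre is formed. The step needs a single regiochemical outcome, and the mirror symmetry of 12 secures it: both aryne carbons carry an ortho methoxyl, so either mode of addition gives the same 5,6,7,8-tetramethoxy pattern, and that methoxyl stabilises the aryl anion until acyl transfer. Excess CsF keeps the acid as its carboxylate so that proton quench to the simple aryl ester should stay minor.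

Step 6
Reactants: 14 2-[4-(benzyloxy)phenyl]-5,6,7,8-tetramethoxy-4H-chromen-4-one
Product: 16 2-[4-(benzyloxy)phenyl]-3-hydroxy-5,6,7,8-tetramethoxy-4H-chromen-4-one, via flavone 2,3-epoxide 15 (not isolated)
Conditions: dimethyldioxirane (ca. 0.08 M in acetone, 3 equiv), CH2Cl2, 0 °C → rt; then p-TsOH·H2O (cat.), CH2Cl2, rt
Reagents that add atoms: dimethyldioxirane, CC1(C)OO1
Why: Electrophilic epoxidation of the flavone C2=C3 bond by the dioxirane, then acid-catalysed opening at C2 (cation stabilised by O1 and the 4-benzyloxyphenyl group) and loss of H3 to the 3-hydroxy enone; C2 and C3 of 15 form racemic, cis by ring fusion, and both become sp2 again.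

Step 7
Reactants: 16 2-[4-(benzyloxy)phenyl]-3-hydroxy-5,6,7,8-tetramethoxy-4H-chromen-4-one
Product: 17 3,5,4'-trihydroxy-6,7,8-trimethoxyflavone
Conditions: BCl3 (1 M in CH2Cl2, 6 equiv), C6HMe5 (3 equiv), CH2Cl2, −78 → 0 °C; then MeOH, 1 M HCl, rt
Reagents that add atoms: none
Why: Boron chelation between C4=O and O5 should direct chloride to the O5 methyl only (the peri-selective Lewis-acid demethylation of 5-methoxyflavones), the same reagent cleaves the benzyl aryl ether with pentamethylbenzene trapping the benzyl cation, and methanolic acid frees the 3- and 5-hydroxyls from boron.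

Compound list
1 | 1,2,3,4-tetramethoxybenzene | COc1ccc(OC)c(OC)c1OC | starting material
2 | (2,3,4,5-tetramethoxyphenyl)lithium | [Li]c1cc(OC)c(OC)c(OC)c1OC | intermediate
3 | dimethyl (2,3,4,5-tetramethoxyphenyl)boronate | COB(OC)c1cc(OC)c(OC)c(OC)c1OC | intermediate
4 | 2,3,4,5-tetramethoxyphenol | COc1cc(O)c(OC)c(OC)c1OC | intermediate
5 | 2-bromo-3,4,5,6-tetramethoxyphenol | COc1c(Br)c(O)c(OC)c(OC)c1OC | intermediate
6 | (2-bromo-3,4,5,6-tetramethoxyphenoxy)trimethylsilane | COc1c(Br)c(O[Si](C)(C)C)c(OC)c(OC)c1OC | intermediate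
7 | lithium 2,3,4,5-tetramethoxy-6-(trimethylsilyl)phenoxide | [Li+].COc1c([Si](C)(C)C)c([O-])c(OC)c(OC)c1OC | intermediate
8 | 2,3,4,5-tetramethoxy-6-(trimethylsilyl)phenyl trifluoromethanesulfonate | COc1c([Si](C)(C)C)c(OS(=O)(=O)C(F)(F)F)c(OC)c(OC)c1OC | intermediate
9 | 1-(benzyloxy)-4-ethynylbenzene | C#Cc1ccc(OCc2ccccc2)cc1 | starting material
10 | lithium [4-(benzyloxy)phenyl]acetylide | [Li]C#Cc1ccc(OCc2ccccc2)cc1 | intermediate
11 | 3-[4-(benzyloxy)phenyl]prop-2-ynoic acid | OC(=O)C#Cc1ccc(OCc2ccccc2)cc1 | intermediate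
12 | 3,4,5,6-tetramethoxybenzyne (1,2-didehydro-3,4,5,6-tetramethoxybenzene) | COC1=C(OC)C(OC)=C(OC)C#C1 | intermediate
13 | caesium 2-{3-[4-(benzyloxy)phenyl]prop-2-ynoyl}-3,4,5,6-tetramethoxyphenoxide | [Cs+].COc1c([O-])c(C(=O)C#Cc2ccc(OCc3ccccc3)cc2)c(OC)c(OC)c1OC | intermediate
14 | 2-[4-(benzyloxy)phenyl]-5,6,7,8-tetramethoxy-4H-chromen-4-one | COc1c(OC)c(OC)c2c(=O)cc(-c3ccc(OCc4ccccc4)cc3)oc2c1OC | intermediate
15 | (±)-1a-[4-(benzyloxy)phenyl]-3,4,5,6-tetramethoxy-1a,7a-dihydro-7H-oxireno[2,3-b]chromen-7-one (the 2,3-epoxide of 14, cis-fused, racemic) | COc1c(OC)c(OC)c2c(c1OC)OC1(c3ccc(OCc4ccccc4)cc3)OC1C2=O | intermediate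
16 | 2-[4-(benzyloxy)phenyl]-3-hydroxy-5,6,7,8-tetramethoxy-4H-chromen-4-one | COc1c(OC)c(OC)c2c(=O)c(O)c(-c3ccc(OCc4ccccc4)cc3)oc2c1OC | intermediate
17 | 3,5,4'-trihydroxy-6,7,8-trimethoxyflavone (achiral) | COc1c(OC)c(O)c2c(=O)c(O)c(-c3ccc(O)cc3)oc2c1OC | target

Total step count: 7. Longest linear sequence: 6 (steps 1, 2, 3, 5, 6, 7).

Steps most likely to fail:

Step 5. The propiolate may decarboxylate before it is O-arylated, the aryl anion may be protonated before acyl transfer, or the phenoxide may close 5-exo. The fallback would set out from phenol 4 and alkyne 9. Phenol 4 would be iodinated with N-iodosuccinimide at its only free position to 2-iodo-3,4,5,6-tetramethoxyphenol F1. F1, 9 and CO would then be joined by a carbonylative Sonogashira annulation (PdCl2(PPh3)2, Et2NH, CO, 120 °C). This passes through 3-[4-(benzyloxy)phenyl]-1-(2-hydroxy-3,4,5,6-tetramethoxyphenyl)prop-2-yn-1-one F2, which would close in the same flask and come back to the route at 14.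

Step 6. Epoxidation of the electron-poor C2=C3 bond may be slow enough for oxidation at the benzylic CH2 of the ether to compete, or the epoxide may open unproductively. The fallback would set out from 14. C3 would be deprotonated with LDA in THF at −78 °C to 2-[4-(benzyloxy)phenyl]-3-lithio-5,6,7,8-tetramethoxy-4H-chromen-4-one F3. This would be trapped with B(OMe)3 as dimethyl {2-[4-(benzyloxy)phenyl]-5,6,7,8-tetramethoxy-4-oxo-4H-chromen-3-yl}boronate F4 and oxidised with H2O2 in AcOH, coming back at 16.

Step 7. Cleavage may run on to the O6 methyl once boron is bound at O5, may stall because boron is tied up at O3, or the benzyl cation may alkylate ring B. The fallback would set out from 16 and separate the two events. Hydrogenolysis (H2, 10% Pd/C, EtOAc–MeOH) would give 3,4'-dihydroxy-5,6,7,8-tetramethoxyflavone F5. Its O5 methyl would then be removed with anhydrous AlCl3 in MeCN followed by dilute HCl, coming back at 17.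

Further compounds
F1 | step 5 | 2-iodo-3,4,5,6-tetramethoxyphenol | COc1c(I)c(O)c(OC)c(OC)c1OC
F2 | step 5 | 3-[4-(benzyloxy)phenyl]-1-(2-hydroxy-3,4,5,6-tetramethoxyphenyl)prop-2-yn-1-one | COc1c(O)c(C(=O)C#Cc2ccc(OCc3ccccc3)cc2)c(OC)c(OC)c1OC
F3 | step 6 | 2-[4-(benzyloxy)phenyl]-3-lithio-5,6,7,8-tetramethoxy-4H-chromen-4-one | COc1c(OC)c(OC)c2c(=O)c([Li])c(-c3ccc(OCc4ccccc4)cc3)oc2c1OC
F4 | step 6 | dimethyl {2-[4-(benzyloxy)phenyl]-5,6,7,8-tetramethoxy-4-oxo-4H-chromen-3-yl}boronate | COB(OC)c1c(-c2ccc(OCc3ccccc3)cc2)oc2c(OC)c(OC)c(OC)c(OC)c2c1=O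
F5 | step 7 | 3,4'-dihydroxy-5,6,7,8-tetramethoxyflavone | COc1c(OC)c(OC)c2c(=O)c(O)c(-c3ccc(O)cc3)oc2c1OC
A1 | direct plan | 2-[4-(benzyloxy)phenyl]-3-hydroxy-4H-pyran-4-one | O=c1ccoc(-c2ccc(OCc3ccccc3)cc2)c1O
A2 | direct plan | 3-(benzyloxy)-2-[4-(benzyloxy)phenyl]-5-iodo-4H-pyran-4-one | O=c1c(I)coc(-c2ccc(OCc3ccccc3)cc2)c1OCc1ccccc1
A3 | direct plan | dimethyl squarate (3,4-dimethoxycyclobut-3-ene-1,2-dione) | COC1=C(OC)C(=O)C1=O
A4 | direct plan | (±)-4-{5-(benzyloxy)-6-[4-(benzyloxy)phenyl]-4-oxo-4H-pyran-3-yl}-4-hydroxy-2,3-dimethoxycyclobut-2-en-1-one | COC1=C(OC)C(O)(c2coc(-c3ccc(OCc4ccccc4)cc3)c(OCc3ccccc3)c2=O)C1=O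
A5 | direct plan | 3,4'-bis(benzyloxy)-5,8-dihydroxy-6,7-dimethoxyflavone | O=c1c(OCc2ccccc2)c(-c2ccc(OCc3ccccc3)cc2)oc2c(O)c(OC)c(OC)c(O)c12
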